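**Assumptions**
- Target numbering used below: ring CH = C14; ring carbons C1 (the CH2 attached to C2H=) through C13; carbinol carbon = C15; side chain C16–C24. The target is (14R,15S), all-E.
- Me3Al, LiC≡CH·EDA, vinylMgBr, Cp2Zr(H)Cl, 9-BBN and silyl chlorides/triflates are treated as reagents. Optical purity is that of the Sharpless step (about 90–95% ee expected).

## Retrosynthetic overview
1. Colleterpenol ⇐ its O-TES ether; the only ring (14-membered) is closed in the penultimate step at C11–C12 by an intramolecular B-alkyl Suzuki coupling of an open-chain C30 vinyl bromide.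
2. That seco compound ⇐ Negishi sp3–sp2 coupling at C1–C2 of a C17 alkyl iodide (both stereocentres, side chain, vinyl group) with a C13 iodo/bromo triene.
3. C17 iodide ⇐ (2E,6E)-farnesol: Sharpless epoxidation fixes C15, anti vinyl-cuprate opening at the epoxide CH fixes C14. Farnesol ⇐ two small alkynes by Zr-catalysed carboalumination and Negishi coupling.
4. C13 triene ⇐ two pent-3-yn-1-ol units (hydrozirconation–halogenation, Negishi coupling), then acetylide homologation and carboalumination–iodination.

## Route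

**Side-chain vinyl iodide**

Step 1
Reactants: 1, 5-bromo-2-methylpent-2-ene
Product: 2, 6-methylhept-5-en-1-yne
Conditions: LiC≡CH·EDA, DMSO, 10 °C → rt
Reagents that add atoms: lithium acetylide (ethylenediamine complex), [Li]C#C
Why: SN2 alkylation of acetylide by a primary bromide in DMSO; the trisubstituted alkene is inert.

Step 2
Reactants: 2, 6-methylhept-5-en-1-yne
Product: 3, (1E)-1-iodo-2,6-dimethylhepta-1,5-diene
Conditions: Me3Al, Cp2ZrCl2 (cat.), CH2Cl2, rt; then I2, THF, −30 °C
Reagents that add atoms: trimethylaluminium, C[Al](C)C; iodine, II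
Why: Negishi Zr-catalysed carboalumination adds Me–Al syn with Al terminal, and iodinolysis with retention gives the E vinyl iodide.

**C17 fragment (stereodiad and side chain)**

Step 3
Reactants: 4, but-3-yn-1-ol
Product: 5, 4-(trimethylsilyl)but-3-yn-1-ol
Conditions: n-BuLi (2.2 equiv), THF, −78 °C; TMSCl (2.3 equiv); then 1 M HCl
Reagents that add atoms: chlorotrimethylsilane, C[Si](C)(C)Cl
Why: C,O-bis-silylation of the dianion followed by selective acidic cleavage of the O–Si bond protects the alkyne C–H.

Step 4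
Reactants: 5, 4-(trimethylsilyl)but-3-yn-1-ol
Product: 6, (4-iodobut-1-yn-1-yl)trimethylsilane
Conditions: PPh3, imidazole, I2, CH2Cl2, 0 °C → rt
Reagents that add atoms: iodine, II
Why: Appel iodination, SN2 at the primary carbinol.

Step 5
Reactants: 6, (4-iodobut-1-yn-1-yl)trimethylsilane; 3, (1E)-1-iodo-2,6-dimethylhepta-1,5-diene
Product: 7, [(5E)-6,10-dimethylundeca-5,9-dien-1-yn-1-yl]trimethylsilane
Conditions: 6, t-BuLi (2.1 equiv), Et2O, −78 °C; ZnBr2, THF; then 3, Pd(PPh3)4 (3 mol %), THF, rt
Reagents that add atoms: none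
Why: Negishi alkylzinc–alkenyl iodide cross-coupling proceeds with full retention of the E geometry (Negishi's 1,5-diene construction).

Step 6
Reactants: 7, [(5E)-6,10-dimethylundeca-5,9-dien-1-yn-1-yl]trimethylsilane
Product: 8, (5E)-6,10-dimethylundeca-5,9-dien-1-yne
Conditions: K2CO3, MeOH, rt
Reagents that add atoms: none
Why: Methanolysis of the alkynyl–silicon bond frees the terminal alkyne.

Step 7
Reactants: 8, (5E)-6,10-dimethylundeca-5,9-dien-1-yne
Product: 9, (2E,6E)-farnesol [(2E,6E)-3,7,11-trimethyldodeca-2,6,10-trien-1-ol]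
Conditions: Me3Al, Cp2ZrCl2 (cat.), (CH2Cl)2, rt; then n-BuLi, THF, −78 °C; (CH2O)n, → rt
Reagents that add atoms: trimethylaluminium, C[Al](C)C; paraformaldehyde (as formaldehyde), C=O
Why: Zr-catalysed syn carboalumination, then trapping of the alkenyl alanate with formaldehyde, gives the E allylic alcohol.

Step 8
Reactants: 9, (2E,6E)-farnesol
Product: 10, (2S,3S)-2,3-epoxyfarnesol {[(2S,3S)-3-[(3E)-4,8-dimethylnona-3,7-dien-1-yl]-3-methyloxiran-2-yl]methanol}
Conditions: Ti(OiPr)4 (10 mol %), L-(+)-DET (12 mol %), t-BuOOH, 4 Å MS, CH2Cl2, −20 °C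
Reagents that add atoms: tert-butyl hydroperoxide, CC(C)(C)OO
Why: Sharpless asymmetric epoxidation is directed by the allylic OH, so only the 2,3-alkene reacts, and L-(+)-tartrate gives the (2S,3S) epoxide; this sets the future C15–O stereocentre.

Step 9
Reactants: 10, (2S,3S)-2,3-epoxyfarnesol
Product: 11, (2R,3S,6E)-2-ethenyl-3,7,11-trimethyldodeca-6,10-diene-1,3-diol
Conditions: CH2=CHMgBr (5 equiv), CuI (0.5 equiv), THF, −30 → 0 °C
Reagents that add atoms: vinylmagnesium bromide, C=C[Mg]Br
Why: Cuprate SN2 opening occurs at the less substituted epoxide carbon anti to oxygen, so inversion there sets the future C14 (2R) while the tertiary C–O centre (3S) is untouched.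

Step 10
Reactants: 11, (2R,3S,6E)-2-ethenyl-3,7,11-trimethyldodeca-6,10-diene-1,3-diol
Product: 12, (2S,3S,6E)-2-ethenyl-1-iodo-3,7,11-trimethyldodeca-6,10-dien-3-ol
Conditions: PPh3, imidazole, I2 (pre-mixed), CH2Cl2, 0 °C
Reagents that add atoms: iodine, II
Why: Appel iodination is selective for the primary over the tertiary hydroxyl, and pre-forming the phosphonium iodide avoids free I2 and iodoetherification (the descriptor changes only through CIP priority).

Step 11
Reactants: 12, (2S,3S,6E)-2-ethenyl-1-iodo-3,7,11-trimethyldodeca-6,10-dien-3-ol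
Product: 13, triethyl{[(2S,3S,6E)-2-ethenyl-1-iodo-3,7,11-trimethyldodeca-6,10-dien-3-yl]oxy}silane
Conditions: TESOTf, 2,6-lutidine, CH2Cl2, −78 → 0 °C
Reagents that add atoms: triethylsilyl triflate, CC[Si](CC)(CC)OS(=O)(=O)C(F)(F)F
Why: Silyl triflate silylation masks the tertiary alcohol so that the iodide can be metalated later.

**C13 fragment (ring carbons C2–C11)**

Step 12
Reactants: 14, pent-3-yn-1-ol
Product: 15, tert-butyldimethyl(pent-3-yn-1-yloxy)silane
Conditions: TBSCl, imidazole, DMF, rt
Reagents that add atoms: tert-butyldimethylsilyl chloride, CC(C)(C)[Si](C)(C)Cl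
Why: Standard silyl protection of the primary alcohol.

Step 13
Reactants: 15, tert-butyldimethyl(pent-3-yn-1-yloxy)silane
Product: 16, tert-butyl{[(3E)-4-iodopent-3-en-1-yl]oxy}dimethylsilane
Conditions: Cp2Zr(H)Cl (2.5 equiv), THF, 50 °C; then I2, 0 °C
Reagents that add atoms: iodine, II
Why: Schwartz hydrozirconation is syn and, with excess reagent and heat, equilibrates Zr to the methyl-bearing carbon; iodinolysis with retention gives the (E)-2-iodo-2-alkene.

Step 14
Reactants: 14, pent-3-yn-1-ol
Product: 17, 5-iodopent-2-yne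
Conditions: PPh3, imidazole, I2, CH2Cl2, 0 °C → rt
Reagents that add atoms: iodine, II
Why: Appel iodination of the primary alcohol.

Step 15
Reactants: 17, 5-iodopent-2-yne; 16, tert-butyl{[(3E)-4-iodopent-3-en-1-yl]oxy}dimethylsilane
Product: 18, tert-butyldimethyl{[(3E)-4-methylnon-3-en-7-yn-1-yl]oxy}silane
Conditions: 17, Zn dust (TMSCl/BrCH2CH2Br-activated), THF, 40 °C; then 16, Pd(PPh3)4 (5 mol %), THF, rt
Reagents that add atoms: none
Why: Negishi coupling of the homopropargylic zinc iodide with the alkenyl iodide retains the E geometry; the internal alkyne is inert.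

Step 16
Reactants: 18, tert-butyldimethyl{[(3E)-4-methylnon-3-en-7-yn-1-yl]oxy}silane
Product: 19, {[(3E,7E)-8-bromo-4-methylnona-3,7-dien-1-yl]oxy}(tert-butyl)dimethylsilane
Conditions: Cp2Zr(H)Cl (2.5 equiv), THF, 50 °C; then NBS, 0 °C
Reagents that add atoms: N-bromosuccinimide, O=C1CCC(=O)N1Br
Why: Regioselective syn hydrozirconation of the methyl alkyne and bromination with retention gives the (E)-2-bromo-2-alkene; the trisubstituted alkene does not hydrozirconate.

Step 17
Reactants: 19, {[(3E,7E)-8-bromo-4-methylnona-3,7-dien-1-yl]oxy}(tert-butyl)dimethylsilane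
Product: 20, (3E,7E)-8-bromo-4-methylnona-3,7-dien-1-ol
Conditions: TBAF, THF, rt
Reagents that add atoms: none
Why: Fluoride desilylation; the vinyl bromide is unaffected.

Step 18
Reactants: 20, (3E,7E)-8-bromo-4-methylnona-3,7-dien-1-ol
Product: 21, (2E,6E)-2-bromo-9-iodo-6-methylnona-2,6-diene
Conditions: PPh3, imidazole, I2, CH2Cl2, 0 °C
Reagents that add atoms: iodine, II
Why: Appel iodination of the primary alcohol.

Step 19
Reactants: 21, (2E,6E)-2-bromo-9-iodo-6-methylnona-2,6-diene
Product: 22, (5E,9E)-10-bromo-6-methylundeca-5,9-dien-1-yne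
Conditions: LiC≡CH·EDA, DMSO, 10 °C → rt
Reagents that add atoms: lithium acetylide (ethylenediamine complex), [Li]C#C
Why: SN2 alkylation of acetylide at the primary iodide; the vinyl bromide has no anti H for E2 and survives.

Step 20
Reactants: 22, (5E,9E)-10-bromo-6-methylundeca-5,9-dien-1-yne
Product: 23, (1E,5E,9E)-10-bromo-1-iodo-2,6-dimethylundeca-1,5,9-triene
Conditions: Me3Al, Cp2ZrCl2 (cat.), CH2Cl2, rt; then I2, THF, −30 °C
Reagents that add atoms: trimethylaluminium, C[Al](C)C; iodine, II
Why: Zr-catalysed syn carboalumination and iodinolysis install the E-configured C3-methyl vinyl iodide; the vinyl bromide and the alkene are spectators.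

**Fragment union, ring closure, deprotection**

Step 21
Reactants: 13, triethyl{[(2S,3S,6E)-2-ethenyl-1-iodo-3,7,11-trimethyldodeca-6,10-dien-3-yl]oxy}silane; 23, (1E,5E,9E)-10-bromo-1-iodo-2,6-dimethylundeca-1,5,9-triene
Product: 24, {[(2E,6E,10E,13S,14S,17E)-2-bromo-13-ethenyl-6,10,14,18,22-pentamethyltricosa-2,6,10,17,21-pentaen-14-yl]oxy}triethylsilane
Conditions: 13, t-BuLi (2.1 equiv), Et2O, −78 °C; ZnCl2, THF, → rt; then 23 (1.1 equiv), Pd(PPh3)4 (5 mol %), THF, rt
Reagents that add atoms: none
Why: Negishi coupling of the β-branched primary alkylzinc with the alkenyl iodide forms C1–C2 with retention; oxidative addition at C–I is much faster than at the hindered C–Br, and the stereocentres are not involved.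

Step 22
Reactants: 24, seco vinyl bromide (name as in step 21)
Product: 25, triethyl{[(2S,5E)-6,10-dimethyl-2-[(1R,3E,7E,11E)-4,8,12-trimethylcyclotetradeca-3,7,11-trien-1-yl]undeca-5,9-dien-2-yl]oxy}silane
Conditions: 9-BBN (1.5 equiv), THF, 0 °C → rt; then slow addition to PdCl2(dppf) (20 mol %), AsPh3, Cs2CO3, DMF/THF/H2O, 50 °C, 1 mM
Reagents that add atoms: none
Why: 9-BBN hydroborates only the monosubstituted vinyl group, and intramolecular B-alkyl Suzuki–Miyaura coupling with the vinyl bromide closes the 14-membered ring at C11–C12 with retention of the E geometry.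

Step 23
Reactants: 25, O-TES colleterpenol
Product: 26, colleterpenol, (2S,5E)-6,10-dimethyl-2-[(1R,3E,7E,11E)-4,8,12-trimethylcyclotetradeca-3,7,11-trien-1-yl]undeca-5,9-dien-2-ol
Conditions: TBAF, THF, rt → 40 °C
Reagents that add atoms: none
Why: Fluoride cleavage of the tertiary silyl ether avoids acid, which could dehydrate the tertiary alcohol or cyclise the polyene.

## Compound list
1 | 5-bromo-2-methylpent-2-ene | CC(C)=CCCBr | starting material
2 | 6-methylhept-5-en-1-yne | C#CCCC=C(C)C | intermediate
3 | (1E)-1-iodo-2,6-dimethylhepta-1,5-diene | I/C=C(\C)CCC=C(C)C | intermediate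
4 | but-3-yn-1-ol | C#CCCO | starting material
5 | 4-(trimethylsilyl)but-3-yn-1-ol | C[Si](C)(C)C#CCCO | intermediate
6 | (4-iodobut-1-yn-1-yl)trimethylsilane | C[Si](C)(C)C#CCCI | intermediate
7 | [(5E)-6,10-dimethylundeca-5,9-dien-1-yn-1-yl]trimethylsilane | C[Si](C)(C)C#CCC/C=C(\C)CCC=C(C)C | intermediate
8 | (5E)-6,10-dimethylundeca-5,9-dien-1-yne | C#CCC/C=C(\C)CCC=C(C)C | intermediate
9 | (2E,6E)-farnesol | CC(C)=CCC/C(C)=C/CC/C(C)=C/CO | intermediate
10 | (2S,3S)-2,3-epoxyfarnesol | CC(C)=CCC/C(C)=C/CC[C@]1(C)O[C@H]1CO | intermediate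
11 | (2R,3S,6E)-2-ethenyl-3,7,11-trimethyldodeca-6,10-diene-1,3-diol | CC(C)=CCC/C(C)=C/CC[C@](C)(O)[C@@H](CO)C=C | intermediate
12 | (2S,3S,6E)-2-ethenyl-1-iodo-3,7,11-trimethyldodeca-6,10-dien-3-ol | CC(C)=CCC/C(C)=C/CC[C@](C)(O)[C@@H](CI)C=C | intermediate
13 | triethyl{[(2S,3S,6E)-2-ethenyl-1-iodo-3,7,11-trimethyldodeca-6,10-dien-3-yl]oxy}silane | CC(C)=CCC/C(C)=C/CC[C@](C)(O[Si](CC)(CC)CC)[C@@H](CI)C=C | intermediate
14 | pent-3-yn-1-ol | CC#CCCO | starting material
15 | tert-butyldimethyl(pent-3-yn-1-yloxy)silane | CC#CCCO[Si](C)(C)C(C)(C)C | intermediate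
16 | tert-butyl{[(3E)-4-iodopent-3-en-1-yl]oxy}dimethylsilane | C/C(I)=C\CCO[Si](C)(C)C(C)(C)C | intermediate
17 | 5-iodopent-2-yne | CC#CCCI | intermediate
18 | tert-butyldimethyl{[(3E)-4-methylnon-3-en-7-yn-1-yl]oxy}silane | CC#CCC/C(C)=C/CCO[Si](C)(C)C(C)(C)C | intermediate
19 | {[(3E,7E)-8-bromo-4-methylnona-3,7-dien-1-yl]oxy}(tert-butyl)dimethylsilane | C/C(Br)=C\CC/C(C)=C/CCO[Si](C)(C)C(C)(C)C | intermediate
20 | (3E,7E)-8-bromo-4-methylnona-3,7-dien-1-ol | C/C(Br)=C\CC/C(C)=C/CCO | intermediate
21 | (2E,6E)-2-bromo-9-iodo-6-methylnona-2,6-diene | C/C(Br)=C\CC/C(C)=C/CCI | intermediate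
22 | (5E,9E)-10-bromo-6-methylundeca-5,9-dien-1-yne | C/C(Br)=C\CC/C(C)=C/CCC#C | intermediate
23 | (1E,5E,9E)-10-bromo-1-iodo-2,6-dimethylundeca-1,5,9-triene | C/C(Br)=C\CC/C(C)=C/CC/C(C)=C/I | intermediate
24 | {[(2E,6E,10E,13S,14S,17E)-2-bromo-13-ethenyl-6,10,14,18,22-pentamethyltricosa-2,6,10,17,21-pentaen-14-yl]oxy}triethylsilane | CC(C)=CCC/C(C)=C/CC[C@](C)(O[Si](CC)(CC)CC)[C@H](C=C)C/C=C(\C)CC/C=C(\C)CC/C=C(\C)Br | intermediate
25 | O-triethylsilyl colleterpenol | CC(C)=CCC/C(C)=C/CC[C@](C)(O[Si](CC)(CC)CC)[C@H]1C/C=C(\C)CC/C=C(\C)CC/C=C(\C)CC1 | intermediate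
26 | colleterpenol | CC(C)=CCC/C(C)=C/CC[C@](C)(O)[C@H]1C/C=C(\C)CC/C=C(\C)CC/C=C(\C)CC1 | target

## Summary
Total step count: 23.
Longest linear sequence: 12 steps (steps 3–11 then 21–23 from but-3-yn-1-ol; the path from 1 through steps 1, 2, 5–11, 21–23 is also 12).

Three steps most likely to fail, each with a fallback:

1. **Step 22, macrocyclic B-alkyl Suzuki coupling** (oligomerisation, β-hydride elimination or protodeboronation; hindered trisubstituted vinyl bromide). Fallback: close the ring at the allyl–allyl junction C4–C5 instead, by intramolecular alkylation of an allylic phenyl sulfone carbanion with an allylic bromide (the classical cembranoid ring closure), then Pd/LiBHEt3 desulfonylation. This means coupling 13 by the same Negishi reaction with a protected (E)-3-iodo-2-methylprop-2-en-1-ol (C2–C4), attaching a C5–C11 sulfone/vinyl iodide unit to the vinyl group by intermolecular B-alkyl Suzuki coupling, and converting C4–OH to the bromide.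

2. **Step 9, vinyl-cuprate opening of the trisubstituted epoxy alcohol** (competing Payne rearrangement and C1 attack, halohydrin formation or Lewis-acid rearrangement). Fallback: abandon epoxide opening and build the C14/C15 pair in one step by catalytic asymmetric allylboration (chiral-diol-catalysed ketone crotylboration) of the methyl ketone (5E)-6,10-dimethylundeca-5,9-dien-2-one with a γ-(silyloxymethyl)allylboronate. The boronate geometry is chosen to give the 14R,15S relationship through the chair transition state, and this delivers the protected analogue of 11 directly.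

3. **Step 21, Negishi union** (hindered β-branched alkylzinc, possible 1,4-silyl migration in the γ-silyloxy alkyllithium, over-coupling at C–Br). Fallback: reverse the order of the two sp3–sp2 bond formations. First join the fragments at C11–C12 by intermolecular B-alkyl Suzuki coupling, which needs no organolithium, using a C1–O-protected version of 13 and the halogen-swapped analogue of 23 (C11–I, C2–Br, made by exchanging I2 and NBS in steps 16 and 20). Then convert C1 to the iodide and close the ring at C1–C2 by intramolecular Ni-catalysed reductive alkyl iodide/vinyl bromide coupling under high dilution.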